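**Retrosynthetic overview**

- The pyran ring is cut at C4–C4a and C3–C2, both made in the last step. It is treated as the formal [4+2] adduct of an O‑aryl oxocarbenium ion (C4a=C8a–O1=C2) and a two‑carbon unit C3–C4, supplied by benzyl N‑vinylcarbamate as an acetylene equivalent (the carbamate is lost afterwards).
- Enabling feature: the benzene ring is a 4,6‑dimethoxyresorcinol, and C4a is the ring carbon between its two oxygens (O1 and the oxygen on C5). These oxygens are equivalent in the free diol, so no protecting group is needed; only C4a can close a six‑membered ring from O1; the free C5–OH activates C4a and binds the chiral acid.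
- The oxocarbenium precursor is an aryl 1,1‑disubstituted enol ether whose =CH2 ends as the C2 methyl. It is made, together with the exocyclic methylene, by double methylenation of a keto aryl ester.
- Side chain: an auxiliary‑controlled Michael addition of 2,6‑dimethylcyclohexanone to methyl vinyl ketone sets the quaternary centre. A temporary cyclohexenone ring (aldol condensation) relays it to the secondary methyl centre and is then opened by ozonolysis.
- Ring order: cyclohexane ring bought; temporary second carbocycle made and cleaved; pyran ring closed last.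

Key step: step 8

Assumption: the (S)‑amine is taken to give the R quaternary centre, as it does with the imine of 2‑methylcyclohexanone; if the sense is opposite, the (R)‑amine is used.
TRIP, 3,3'‑bis(2,4,6‑triisopropylphenyl)‑1,1'‑binaphthyl‑2,2'‑diyl hydrogen phosphate, is used as the antipode that leads to the (2S) chromene; this antipode is assigned by a test reaction.

**Route**

Step 1
Reactants: 1 2,6-dimethylcyclohexan-1-one (cis/trans mixture); 2 (S)-1-phenylethylamine
Product: 3 N-[(1S)-1-phenylethyl]-2,6-dimethylcyclohexan-1-imine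
Conditions: TsOH·H2O (cat.), toluene, reflux, azeotropic removal of water
Reagents that add atoms: none
Why: Acid‑catalysed condensation of a ketone with a primary amine (imine formation) driven by removal of water; no stereocentre of the target is set, and the ring α‑centres stay mobile through imine–enamine tautomerism.

Step 2
Reactants: 3 N-[(1S)-1-phenylethyl]-2,6-dimethylcyclohexan-1-imine; 4 methyl vinyl ketone
Product: 6 (2R)-2,6-dimethyl-2-(3-oxobutyl)cyclohexan-1-one (epimers at C6), via Michael-adduct imine 5 (not isolated)
Conditions: 4 (1.5 equiv), THF, 40 °C; then 10% aq AcOH, 25 °C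
Reagents that add atoms: water, O
Why: Auxiliary‑controlled deracemising Michael addition, in which the more substituted secondary enamine tautomer of 3 adds to the enone in an aza‑ene‑like transition state on the face away from the phenyl group of the auxiliary, which should set the quaternary centre as R, while C6 is left uncontrolled and hydrolysis releases the auxiliary.

Step 3
Reactants: 6 (2R)-2,6-dimethyl-2-(3-oxobutyl)cyclohexan-1-one
Product: 8 (4aR,8R)-4a,8-dimethyl-4,4a,5,6,7,8-hexahydronaphthalen-2(3H)-one, via bicyclic ketol 7 (not isolated)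
Conditions: NaOMe, MeOH, 25 → 60 °C
Reagents that add atoms: none
Why: Intramolecular aldol condensation (second stage of a Robinson annulation) under equilibrating conditions, in which C8 epimerises through the extended enolate to the isomer with the C8 methyl equatorial and trans to the axial angular methyl (the cis isomer needs a syn‑diaxial methyl pair), so that the secondary methyl centre is relayed from the quaternary one by thermodynamic substrate control in the temporary ring.

Step 4
Reactants: 8 (4aR,8R)-4a,8-dimethyl-4,4a,5,6,7,8-hexahydronaphthalen-2(3H)-one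
Product: 10 3-[(1R,3R)-1,3-dimethyl-2-oxocyclohexyl]propanoic acid, via alpha-keto acid 9 (not isolated)
Conditions: O3, EtOAc/AcOH, −20 °C; then 30% H2O2, 25 °C
Reagents that add atoms: ozone, [O-][O+]=O; hydrogen peroxide, OO
Why: Ozonolysis of the enone C=C bond with oxidative work‑up, the classical degradation of a cyclohexenone to a nor‑keto acid, in which C8a becomes the ring ketone and the α‑keto acid 9 loses C1 as CO2, while the non‑basic conditions leave the quaternary centre and the now α‑methyl centre untouched.

Step 5
Reactants: 11 1,5-dibromo-2,4-dimethoxybenzene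
Product: 13 4,6-dimethoxybenzene-1,3-diol, via bromophenol 12 (not isolated)
Conditions: Pd2(dba)3 (cat.), tBuXPhos, KOH, 1,4-dioxane/H2O, 100 °C, argon; then aq HCl
Reagents that add atoms: potassium hydroxide KOH, [K+].[OH-]
Why: Palladium‑catalysed hydroxylation of aryl bromides with hydroxide (C–O cross‑coupling, in which the bulky biarylphosphine promotes C–O reductive elimination and holds back diaryl ether formation), applied at both C–Br bonds; no stereocentre is involved.

Step 6
Reactants: 10 3-[(1R,3R)-1,3-dimethyl-2-oxocyclohexyl]propanoic acid; 13 4,6-dimethoxybenzene-1,3-diol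
Product: 14 5-hydroxy-2,4-dimethoxyphenyl 3-[(1R,3R)-1,3-dimethyl-2-oxocyclohexyl]propanoate
Conditions: 13 (3 equiv), N,N'-diisopropylcarbodiimide, DMAP (cat.), CH2Cl2, 0 → 25 °C
Reagents that add atoms: none
Why: Steglich esterification of a phenol, in which the two hydroxyl groups of 13 are equivalent by symmetry so that mono‑acylation at either gives the same ester, the excess of diol holds back the diester, and the hindered ketone with its α‑centre is not touched.

Step 7
Reactants: 14 5-hydroxy-2,4-dimethoxyphenyl 3-[(1R,3R)-1,3-dimethyl-2-oxocyclohexyl]propanoate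
Product: 16 5-({4-[(1R,3R)-1,3-dimethyl-2-methylidenecyclohexyl]but-1-en-2-yl}oxy)-2,4-dimethoxyphenol, via methylidene ester 15 (not isolated)
Conditions: Cp2TiMe2 (excess), toluene/THF, 70 °C, dark; filtration through basic alumina
Reagents that add atoms: dimethyltitanocene Cp2TiMe2, C[Ti](C)(C1C=CC=C1)C1C=CC=C1
Why: Carbonyl methylenation by the titanocene methylidene formed thermally from Cp2TiMe2, a non‑basic reagent that should convert the hindered enolisable ketone into the exocyclic methylene without epimerisation of the α‑methyl centre and the aryl ester into the 2‑aryloxy‑1‑alkene, the phenol being held as a titanium phenoxide until work‑up.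

Step 8
Reactants: 16 5-({4-[(1R,3R)-1,3-dimethyl-2-methylidenecyclohexyl]but-1-en-2-yl}oxy)-2,4-dimethoxyphenol; 17 benzyl N-vinylcarbamate
Product: 19 metachromin B, via chroman carbamate 18 (not isolated)
Conditions: 17 (2.5 equiv, slow addition), TRIP (5 mol %, antipode chosen for the (2S) chromene), 4 Å MS, toluene, −40 °C; then 25 °C
Reagents that add atoms: none
Why: Proposed new method: the chiral acid protonates the enol ether at its methylene carbon (which becomes the C2 methyl) to give a contact ion pair of the O‑aryl oxocarbenium ion (C4a=C8a–O1=C2, a cationic 2‑oxadiene) and the phosphate, the β‑carbon of the enecarbamate adds to C2 (bond C3–C2), the N‑acyliminium ion so formed at C4 is trapped by C4a (bond C4–C4a), and on warming benzyl carbamate is lost from the doubly ortho‑oxygenated benzylic position to leave the C3=C4 alkene. The closest known reaction types are the oxa‑Povarov reaction of aldehyde‑derived aryl oxocarbenium ions with alkenes, the phosphoric‑acid‑catalysed Povarov and aza‑ene reactions of enecarbamates, and phosphoric‑acid‑catalysed additions of carbon nucleophiles to oxocarbenium ions made by protonation of vinyl ethers, so the step is a stepwise formal [4+2] annulation. The pyran ring closes by a 6‑exo‑trig Friedel–Crafts (Mannich‑type) attack of C4a on the exocyclic C=N bond. C2, the only new stereocentre that survives, is set in the first C–C bond formation under catalyst control, the phosphate being hydrogen‑bonded to the N–H of the enecarbamate and to the free C5–OH and ion‑paired with the oxocarbenium ion; the remote side‑chain centres have no influence and the C4 centre is erased in the elimination. The step needs face selectivity at a cation whose two alkyl arms are methyl and a CH2CH2 chain (helped by the bulk of the γ‑quaternary chain and the anchoring OH, level not predictable), site selectivity for C4a over C7 (secured by the O1 tether, as only C4a can close a six‑membered ring), and chemoselectivity against Prins attack of the exocyclic methylene on C2 and against cross‑reaction of the two acid‑labile alkenes (secured by the low temperature, the moderate acidity of the phosphoric acid, and the higher nucleophilicity, excess and slow addition of 17).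

**Compound list**

1 | 2,6-dimethylcyclohexan-1-one (cis/trans mixture) | CC1CCCC(C)C1=O | starting material
2 | (S)-1-phenylethylamine | C[C@H](N)c1ccccc1 | starting material
3 | N-[(1S)-1-phenylethyl]-2,6-dimethylcyclohexan-1-imine (ring centres mobile) | C[C@H](N=C1C(C)CCCC1C)c1ccccc1 | intermediate
4 | methyl vinyl ketone (but-3-en-2-one) | CC(=O)C=C | starting material
5 | Michael-adduct imine, 4-[(1R)-1,3-dimethyl-2-{[(1S)-1-phenylethyl]imino}cyclohexyl]butan-2-one (not isolated; epimers at C3) | C[C@H](N=C1C(C)CCC[C@]1(C)CCC(C)=O)c1ccccc1 | intermediate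
6 | (2R)-2,6-dimethyl-2-(3-oxobutyl)cyclohexan-1-one (epimers at C6) | CC(=O)CC[C@@]1(C)CCCC(C)C1=O | intermediate
7 | bicyclic ketol, (4aR)-8a-hydroxy-4a,8-dimethyloctahydronaphthalen-2(1H)-one (not isolated; epimers at C8 and C8a) | O=C1CC[C@@]2(C)CCCC(C)C2(O)C1 | intermediate
8 | (4aR,8R)-4a,8-dimethyl-4,4a,5,6,7,8-hexahydronaphthalen-2(3H)-one (methyl groups trans) | O=C1CC[C@@]2(C)CCC[C@@H](C)C2=C1 | intermediate
9 | alpha-keto acid, 4-[(1R,3R)-1,3-dimethyl-2-oxocyclohexyl]-2-oxobutanoic acid (not isolated) | OC(=O)C(=O)CC[C@@]1(C)CCC[C@@H](C)C1=O | intermediate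
10 | 3-[(1R,3R)-1,3-dimethyl-2-oxocyclohexyl]propanoic acid | OC(=O)CC[C@@]1(C)CCC[C@@H](C)C1=O | intermediate
11 | 1,5-dibromo-2,4-dimethoxybenzene | COc1cc(OC)c(Br)cc1Br | starting material
12 | 5-bromo-2,4-dimethoxyphenol (not isolated) | COc1cc(OC)c(Br)cc1O | intermediate
13 | 4,6-dimethoxybenzene-1,3-diol | COc1cc(OC)c(O)cc1O | intermediate
14 | 5-hydroxy-2,4-dimethoxyphenyl 3-[(1R,3R)-1,3-dimethyl-2-oxocyclohexyl]propanoate | COc1cc(OC)c(OC(=O)CC[C@@]2(C)CCC[C@@H](C)C2=O)cc1O | intermediate
15 | methylidene ester, 5-hydroxy-2,4-dimethoxyphenyl 3-[(1R,3R)-1,3-dimethyl-2-methylidenecyclohexyl]propanoate (not isolated) | COc1cc(OC)c(OC(=O)CC[C@@]2(C)CCC[C@@H](C)C2=C)cc1O | intermediate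
16 | 5-({4-[(1R,3R)-1,3-dimethyl-2-methylidenecyclohexyl]but-1-en-2-yl}oxy)-2,4-dimethoxyphenol | COc1cc(OC)c(OC(=C)CC[C@@]2(C)CCC[C@@H](C)C2=C)cc1O | intermediate
17 | benzyl N-vinylcarbamate (benzyl N-ethenylcarbamate) | C=CNC(=O)OCc1ccccc1 | starting material
18 | chroman carbamate, benzyl N-[(2S)-2-{2-[(1R,3R)-1,3-dimethyl-2-methylidenecyclohexyl]ethyl}-5-hydroxy-6,8-dimethoxy-2-methyl-3,4-dihydro-2H-chromen-4-yl]carbamate (not isolated; epimers at C4) | C=C1[C@H](C)CCC[C@]1(C)CC[C@@]1(C)CC(NC(=O)OCc2ccccc2)c2c(O)c(OC)cc(OC)c2O1 | intermediate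
19 | metachromin B, (2S)-2-{2-[(1R,3R)-1,3-dimethyl-2-methylidenecyclohexyl]ethyl}-6,8-dimethoxy-2-methyl-2H-chromen-5-ol | C=C1[C@H](C)CCC[C@]1(C)CC[C@@]1(C)C=Cc2c(O)c(OC)cc(OC)c2O1 | target

**Step count and risks**

Total step count: 8. Longest linear sequence: 7 steps (steps 1–4 and 6–8); step 5 is a one‑step branch.

Steps most likely to fail:

1. Step 8 (proposed new method). What may go wrong:
   - insufficient discrimination of the two faces of C2 by the catalyst, so that both C2 epimers form;
   - cross‑reaction of the two acid‑labile alkenes (self‑condensation of either partner, aza‑Friedel–Crafts alkylation of C7 by the protonated enecarbamate);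
   - Prins capture of the oxocarbenium ion by the exocyclic methylene;
   - ionisation of the O1–C2 bond of the product with loss of configuration.

   Fallback with known chemistry, setting out from 16 and returning at 19: the enol ether 16 is hydrolysed (PPTS, wet acetone) to the methyl ketone 4-[(1R,3R)-1,3-dimethyl-2-methylidenecyclohexyl]butan-2-one F1, with recovery of 13. Horner–Wadsworth–Emmons olefination (triethyl phosphonoacetate, NaH, THF) gives the enoate ethyl (2E)-5-[(1R,3R)-1,3-dimethyl-2-methylidenecyclohexyl]-3-methylpent-2-enoate F2, separated from its Z isomer. Reduction with iBu2AlH gives the allylic alcohol (2E)-5-[(1R,3R)-1,3-dimethyl-2-methylidenecyclohexyl]-3-methylpent-2-en-1-ol F3, and ClCO2Me/pyridine gives the carbonate (2E)-5-[(1R,3R)-1,3-dimethyl-2-methylidenecyclohexyl]-3-methylpent-2-en-1-yl methyl carbonate F4. Asymmetric Tsuji–Trost O‑allylation of an excess of 13 with F4 (Pd2(dba)3·CHCl3 and the antipode of N,N'-(cyclohexane-1,2-diyl)bis(2-diphenylphosphinobenzamide) that leads to S, CH2Cl2) should give the branched tertiary ether 5-({(3S)-5-[(1R,3R)-1,3-dimethyl-2-methylidenecyclohexyl]-3-methylpent-1-en-3-yl}oxy)-2,4-dimethoxyphenol F5; here the E geometry of the carbonate and the ligand fix the configuration. Hydroboration of the vinyl group with 9‑BBN and oxidation with NaBO3·4H2O (the hindered exocyclic methylene is left) gives the alcohol (3S)-5-[(1R,3R)-1,3-dimethyl-2-methylidenecyclohexyl]-3-(5-hydroxy-2,4-dimethoxyphenoxy)-3-methylpentan-1-ol F6. Oxidation with TEMPO/PhI(OAc)2 gives the aldehyde (3S)-5-[(1R,3R)-1,3-dimethyl-2-methylidenecyclohexyl]-3-(5-hydroxy-2,4-dimethoxyphenoxy)-3-methylpentanal F7. Camphorsulfonic acid (cat.) in toluene closes the ring by Friedel–Crafts hydroxyalkylation at C4a to the chromanol (2S)-2-{2-[(1R,3R)-1,3-dimethyl-2-methylidenecyclohexyl]ethyl}-6,8-dimethoxy-2-methyl-3,4-dihydro-2H-chromene-4,5-diol F8, which loses water in the same flask to give 19.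

2. Step 7. What may go wrong:
   - consumption of the titanium reagent by the phenol;
   - incomplete conversion of the hindered ketone at a temperature that the enol ether tolerates;
   - hydrolysis of the enol ether during isolation.

   Fallback, setting out from 14 and returning at 16: the two olefinations are separated. A Takai–Lombardo methylenation (Zn, CH2Br2, TiCl4, THF/CH2Cl2, 0 → 25 °C), a geminal dimetallic reagent that converts ketones but not esters and does not epimerise α‑centres, gives the methylidene ester 15 as an isolated compound. Cp2TiMe2 then has only the aryl ester to convert and gives 16.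

3. Step 5. What may go wrong:
   - stalling after the first C–O coupling, because oxidative addition to the electron‑rich bromophenolate is slow;
   - diaryl ether formation;
   - air oxidation of the electron‑rich diol.

   Fallback, setting out from 11 and returning at 13: double Miyaura borylation (B2pin2, PdCl2(dppf), KOAc, 1,4‑dioxane, 90 °C) gives the bis(boronate) 2,2'-(4,6-dimethoxy-1,3-phenylene)bis(4,4,5,5-tetramethyl-1,3,2-dioxaborolane) F9, and oxidation of both C–B bonds (NaBO3·4H2O, THF/H2O, 25 °C) gives 13.

Further compounds
F1 | step 8 | 4-[(1R,3R)-1,3-dimethyl-2-methylidenecyclohexyl]butan-2-one | CC(=O)CC[C@@]1(C)CCC[C@@H](C)C1=C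
F2 | step 8 | ethyl (2E)-5-[(1R,3R)-1,3-dimethyl-2-methylidenecyclohexyl]-3-methylpent-2-enoate | CCOC(=O)/C=C(\C)CC[C@@]1(C)CCC[C@@H](C)C1=C
F3 | step 8 | (2E)-5-[(1R,3R)-1,3-dimethyl-2-methylidenecyclohexyl]-3-methylpent-2-en-1-ol | OC/C=C(\C)CC[C@@]1(C)CCC[C@@H](C)C1=C
F4 | step 8 | (2E)-5-[(1R,3R)-1,3-dimethyl-2-methylidenecyclohexyl]-3-methylpent-2-en-1-yl methyl carbonate | COC(=O)OC/C=C(\C)CC[C@@]1(C)CCC[C@@H](C)C1=C
F5 | step 8 | 5-({(3S)-5-[(1R,3R)-1,3-dimethyl-2-methylidenecyclohexyl]-3-methylpent-1-en-3-yl}oxy)-2,4-dimethoxyphenol | C=C[C@](C)(CC[C@@]1(C)CCC[C@@H](C)C1=C)Oc1cc(O)c(OC)cc1OC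
F6 | step 8 | (3S)-5-[(1R,3R)-1,3-dimethyl-2-methylidenecyclohexyl]-3-(5-hydroxy-2,4-dimethoxyphenoxy)-3-methylpentan-1-ol | OCC[C@](C)(CC[C@@]1(C)CCC[C@@H](C)C1=C)Oc1cc(O)c(OC)cc1OC
F7 | step 8 | (3S)-5-[(1R,3R)-1,3-dimethyl-2-methylidenecyclohexyl]-3-(5-hydroxy-2,4-dimethoxyphenoxy)-3-methylpentanal | O=CC[C@](C)(CC[C@@]1(C)CCC[C@@H](C)C1=C)Oc1cc(O)c(OC)cc1OC
F8 | step 8 | (2S)-2-{2-[(1R,3R)-1,3-dimethyl-2-methylidenecyclohexyl]ethyl}-6,8-dimethoxy-2-methyl-3,4-dihydro-2H-chromene-4,5-diol (epimers at C4) | C=C1[C@H](C)CCC[C@]1(C)CC[C@@]1(C)CC(O)c2c(O)c(OC)cc(OC)c2O1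
F0 | step 7 | none | none
F9 | step 5 | 2,2'-(4,6-dimethoxy-1,3-phenylene)bis(4,4,5,5-tetramethyl-1,3,2-dioxaborolane) | COc1cc(OC)c(B2OC(C)(C)C(C)(C)O2)cc1B1OC(C)(C)C(C)(C)O1
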